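## The problem

- Target 9 is an aryl ketone. C1 (C=O) carries a benzene ring substituted at both ortho positions (OH and CH3). C2 is a methylene. C3 is a quaternary carbon bearing CH3, a vinyl group and the C4–C12 chain with the 6E trisubstituted olefin and the terminal C10=C11 olefin.
- C3 (R) is the only stereocentre. It is acyclic and all-carbon, nothing else in the molecule can direct it, and two of its substituents (C2 and C4) are CH2 groups that differ only further out.
- A catalyst that must tell CH3 from CH2R at a prochiral carbon does so poorly. The reliable, purchasable stereochemical information is the E geometry of the C2=C3 olefin of (2E,6E)-farnesol 1, so the route should turn geometry into configuration.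
- The C1 carbonyl is di-ortho-substituted and hydrogen-bonded to the phenol. Making the aryl–C1 bond or adding to C1 late is unattractive, so the ring is best bought with its acyl carbon in place (ketone 3).
- The three olefins cyclise under protic acid, Lewis acid, π-acids and electrophiles, and the free phenol adds to them under acid. Hydrogenation, hydroboration, ozonolysis and harsh ether cleavage are excluded.
- The feature that makes the key step possible: C2 is α to the C1 aryl ketone and, across C3, homoallylic to the vinyl group (C2–C3–CH=CH2). An oxygen placed on C2 turns C2–C3 into the retron of a carbonyl allylation with allyl transposition, and that oxygen can later be expelled reductively from the C1 ketyl. The OH and CH3 ortho to C1 keep the ketone silent while an aldehyde at C2 reacts.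

## Retrosynthesis

**Adding an oxygen at C2 (9 ⇐ 8 ⇐ 7 ⇐ 6).** No bond of the skeleton is cut; a hydroxyl is added at C2, giving ketol 6, reached back through aryl acetate 8 and diacetate 7. This is preferred to cutting directly at 9 because every direct cut (enolate allylation, conjugate addition) leaves C3 to be set by Me/CH2 discrimination. With the C2 oxygen, C3 can be set relative to a secondary carbinol that catalysts control well and that is then erased. The forward reaction must cleave the C2–O bond without touching C3 or the olefins; one-electron reduction of the α-acyloxy aryl ketone does this.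

**Cutting C2–C3 with reversed polarity (6 ⇒ 4 + 2, via borate 5).** C2 becomes the formyl carbon of aryl glyoxal 4 and C3 the γ-carbon of (2E,6E)-farnesyl pinacol boronate 2. Compared with the normal-polarity cut of the same bond, the allyl unit is now the nucleophile and reacts through a closed chair, so the E geometry of 2 fixes C3 relative to C2, and a chiral acid fixes C2. Both precursors are achiral and each is one step from a commercial compound, while 6 holds the full skeleton and the stereocentre. The forward reaction must attack the aldehyde and not the ketone, bond at the γ-carbon, and be highly anti- and face-selective.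

**Allyl boronate from allyl alcohol (2 ⇒ 1).** The C1–B bond of 2 is traced to the C1–O bond of farnesol 1. The forward borylation must place boron at the primary terminus and leave both E olefins unchanged.

**Formyl carbon from the acetyl methyl (4 ⇒ 3).** The C2 aldehyde of 4 is the oxidised methyl of ketone 3, which already contains the hindered aryl–C1 bond and the ortho OH and CH3. The forward oxidation must spare the arene methyl and the phenol.

## Roads not taken

**Alternative 1: normal-polarity C2–C3 bond (the most obvious cut).**
- Cut: C2 as an enolate equivalent, C3 as the γ-carbon of a farnesyl electrophile, joined by an enantioselective SN2′ substitution.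
- Forward key step: stabilised enolates are not competent in the copper-catalysed SN2′ reactions that handle dialkyl allyl termini. The realistic version therefore uses farnesyl diethyl phosphate A1 and the aluminium acetylide of aryl alkyne A2 under a chiral N-heterocyclic carbene–copper catalyst to give enyne A3, followed by alkyne hydration and O-demethylation.
- Why the chosen plan is better:
  - The oxidation level at C1 has to be corrected after the stereocentre is set. A3 is a 1,6-enyne (C1≡C2 and C6=C7), so π-acid hydration competes with cycloisomerisation.
  - The ortho oxygen can attack the activated alkyne at C2 and give a benzofuran, which places the oxygen on the wrong carbon.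
  - Phenol protection and ether cleavage beside a polyene add steps and risk; the sequence is about six steps.
  - An iridium-type branched allylation with the free enolate would have to tell CH3 from CH2, which is the weak point the chosen plan avoids.

**Alternative 2: C3–vinyl bond by conjugate addition.**
- Cut: the C3–vinyl bond.
- Forward key step: catalytic asymmetric 1,4-addition of a vinyl–metal reagent to enone A4.
- Why the chosen plan is better:
  - A4 must be made geometrically pure, and the usual condensations or olefinations give E/Z mixtures.
  - Its carbonyl is twisted out of conjugation by the two ortho substituents, so it is a poor acceptor.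
  - The catalyst must again distinguish CH3 from CH2CH2R on an acyclic trisubstituted enone, and vinyl transfer to such acceptors has little precedent.
  - The phenol must be protected and freed again.

**Alternative 3: sigmatropic route through a coumarin.**
- Cut: the ortho-hydroxy ketone is read as a 4-hydroxycoumarin that has lost CO2, and C2–C3 is cut as a Claisen retron.
- Forward key step: O-farnesylation of 4-hydroxy-5-methylcoumarin A5 gives ether A6; Claisen rearrangement gives the C3-alkylated coumarin A7 with the vinyl group; alkaline lactone opening and decarboxylation give 9.
- Why the chosen plan is better: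
  - The route is short, but the thermal [3,3] shift has no element that fixes absolute configuration, so 9 would be racemic.
  - Chirality transfer would need a stereogenic, later removable substituent on C1 of the farnesyl unit.
  - A catalytic enantioselective Claisen rearrangement of this ether class that creates the stereocentre at the allyl terminus is not established.
  - Heating invites abnormal Claisen products and phenol–olefin cyclisation.
  - The chosen plan uses the same chair logic (geometry into configuration) but adds a catalyst-controlled carbinol at C2.

Key step: step 3

Assumption: the facial sense of the chiral phosphoric acid known for simple aldehydes is taken to hold for glyoxal 4, which calls for the (S)-acid; if the sense were reversed, the (R)-acid would be used.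

## Route

Step 1
Reactants: 1 (2E,6E)-farnesol
Product: 2 4,4,5,5-tetramethyl-2-[(2E,6E)-3,7,11-trimethyldodeca-2,6,10-trien-1-yl]-1,3,2-dioxaborolane
Conditions: B2pin2 (1.1 equiv), [Pd(MeCN)4](BF4)2 (5 mol %), DMSO/MeOH, rt
Reagents that add atoms: bis(pinacolato)diboron, CC1(C)OB(OC1(C)C)B1OC(C)(C)C(C)(C)O1
Why: Palladium-catalysed borylation of an allylic alcohol (Miyaura-type borylation through a π-allylpalladium intermediate) should place boron at the primary terminus. The C2=C3 geometry should be kept, because syn/anti exchange at the disubstituted terminus would need a σ-allyl complex at the tertiary carbon.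

Step 2
Reactants: 3 1-(2-hydroxy-6-methylphenyl)ethan-1-one
Product: 4 2-(2-hydroxy-6-methylphenyl)-2-oxoacetaldehyde
Conditions: SeO2 (1.2 equiv), 1,4-dioxane/H2O, 90 °C; azeotropic drying (toluene)
Reagents that add atoms: selenium dioxide, O=[Se]=O
Why: Riley oxidation of an aryl methyl ketone through its enol should give the aryl glyoxal; the arene methyl is not activated and the phenol is held in the hydrogen bond to the ketone. The product may rest as its hydrate or ring-closed lactol and is dried before use.

Step 3
Reactants: 4 2-(2-hydroxy-6-methylphenyl)-2-oxoacetaldehyde, 2 4,4,5,5-tetramethyl-2-[(2E,6E)-3,7,11-trimethyldodeca-2,6,10-trien-1-yl]-1,3,2-dioxaborolane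
Product: 6 (2S,3S,6E)-3-ethenyl-2-hydroxy-1-(2-hydroxy-6-methylphenyl)-3,7,11-trimethyldodeca-6,10-dien-1-one, via pinacol borate ester 5 (not isolated)
Conditions: 2 (1.3 equiv), (S)-3,3'-bis(2,4,6-triisopropylphenyl)-1,1'-binaphthyl-2,2'-diyl hydrogen phosphate (5–10 mol %), 4 Å MS, toluene, −30 °C; then aq. NaHCO3
Reagents that add atoms: none
Why: This is an aldehyde allylboration through a closed six-membered chair (Zimmerman–Traxler-type) transition state in its chiral phosphoric-acid-catalysed form, a reaction type known for γ,γ-disubstituted allyl pinacol boronates that gives homoallylic alcohols with a quaternary carbon. The acid hydrogen-bonds to a boronate oxygen and to the formyl C–H of 4, boron binds the aldehyde oxygen, and the γ-carbon of 2 bonds to C2 with allyl transposition, so the C2–C3 bond and the vinyl group form in one event. No ring is closed in the product; the only ring is the transient chair. C2 (S) is set by the catalyst, which should expose the Si face of the formyl group; C3 is set relative to C2 by the chair, in which the aroyl group sits equatorial and the E geometry of 2 puts the C4 chain pseudo-equatorial (anti to the new hydroxyl) and the methyl pseudo-axial. The step needs γ over α attack (inherent to allylboration), aldehyde over ketone (the C1 carbonyl is shielded by the ortho OH and CH3 and deactivated by the hydrogen bond), and high anti and facial selectivity, since both become the enantiomeric purity at C3 once C2 is erased. Both carbons react with polarity opposite to an enolate allylation, so the CH3/CH2 distinction at C3 is made by olefin geometry and not by the catalyst. Low temperature and molecular sieves should hold back the uncatalysed pathway and keep 4 as the free aldehyde.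

Step 4
Reactants: 6 (2S,3S,6E)-3-ethenyl-2-hydroxy-1-(2-hydroxy-6-methylphenyl)-3,7,11-trimethyldodeca-6,10-dien-1-one
Product: 7 (2S,3S,6E)-1-(2-acetoxy-6-methylphenyl)-3-ethenyl-3,7,11-trimethyl-1-oxododeca-6,10-dien-2-yl acetate
Conditions: Ac2O (3 equiv), pyridine, DMAP (cat.), CH2Cl2, 0 °C to rt
Reagents that add atoms: acetic anhydride, CC(=O)OC(C)=O
Why: DMAP-catalysed acyl transfer (Steglich-type) should acetylate both hydroxyls; the C2 acetate is the leaving group for step 5. C3 has no acidic hydrogen and C2 is to be erased, so no stereochemical information is at risk.

Step 5
Reactants: 7 (2S,3S,6E)-1-(2-acetoxy-6-methylphenyl)-3-ethenyl-3,7,11-trimethyl-1-oxododeca-6,10-dien-2-yl acetate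
Product: 9 (3R,6E)-3-ethenyl-1-(2-hydroxy-6-methylphenyl)-3,7,11-trimethyldodeca-6,10-dien-1-one, via aryl acetate 8 (not isolated)
Conditions: SmI2 (2.5 equiv), MeOH, THF, −78 °C; then K2CO3 (cat.), MeOH, rt
Reagents that add atoms: none
Why: Reductive cleavage of an α-acyloxy ketone by SmI2: electron transfer to the aryl ketone gives a ketyl that expels the C2 acetate, a second electron gives the samarium enolate, and methanol protonates it; base-catalysed transesterification then frees the phenol. C3 is not touched, and its descriptor changes from S to R only because C2 loses its oxygen and falls below vinyl in priority.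

## Compound list

1 | (2E,6E)-farnesol, (2E,6E)-3,7,11-trimethyldodeca-2,6,10-trien-1-ol | OC/C=C(\C)CC/C=C(\C)CCC=C(C)C | starting material
2 | 4,4,5,5-tetramethyl-2-[(2E,6E)-3,7,11-trimethyldodeca-2,6,10-trien-1-yl]-1,3,2-dioxaborolane | CC1(C)OB(C/C=C(\C)CC/C=C(\C)CCC=C(C)C)OC1(C)C | intermediate
3 | 1-(2-hydroxy-6-methylphenyl)ethan-1-one | CC(=O)c1c(C)cccc1O | starting material
4 | 2-(2-hydroxy-6-methylphenyl)-2-oxoacetaldehyde | O=CC(=O)c1c(C)cccc1O | intermediate
5 | (2S,3S,6E)-3-ethenyl-1-(2-hydroxy-6-methylphenyl)-3,7,11-trimethyl-2-[(4,4,5,5-tetramethyl-1,3,2-dioxaborolan-2-yl)oxy]dodeca-6,10-dien-1-one | C=C[C@](C)(CC/C=C(\C)CCC=C(C)C)[C@H](OB1OC(C)(C)C(C)(C)O1)C(=O)c1c(C)cccc1O | intermediate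
6 | (2S,3S,6E)-3-ethenyl-2-hydroxy-1-(2-hydroxy-6-methylphenyl)-3,7,11-trimethyldodeca-6,10-dien-1-one | C=C[C@](C)(CC/C=C(\C)CCC=C(C)C)[C@H](O)C(=O)c1c(C)cccc1O | intermediate
7 | (2S,3S,6E)-1-(2-acetoxy-6-methylphenyl)-3-ethenyl-3,7,11-trimethyl-1-oxododeca-6,10-dien-2-yl acetate | C=C[C@](C)(CC/C=C(\C)CCC=C(C)C)[C@H](OC(C)=O)C(=O)c1c(C)cccc1OC(C)=O | intermediate
8 | 2-[(3R,6E)-3-ethenyl-3,7,11-trimethyldodeca-6,10-dienoyl]-3-methylphenyl acetate | C=C[C@](C)(CC/C=C(\C)CCC=C(C)C)CC(=O)c1c(C)cccc1OC(C)=O | intermediate
9 | (3R,6E)-3-ethenyl-1-(2-hydroxy-6-methylphenyl)-3,7,11-trimethyldodeca-6,10-dien-1-one | C=C[C@](C)(CC/C=C(\C)CCC=C(C)C)CC(=O)c1c(C)cccc1O | target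

## Step count and risks

Total steps: 5. Longest linear sequence: 4 steps (1 → 2 → 6 → 7 → 9, or 3 → 4 → 6 → 7 → 9).

**Step 3 (key step).**
- What may go wrong: loss of catalyst control over the formyl face. Glyoxal 4 is far more electrophilic than the aldehydes this catalysis was developed for, and its phenol and ketone offer the acid other hydrogen-bond sites. It can also rest as its lactol. The uncatalysed chair pathway (same relative configuration, no absolute control) may therefore compete.
- Fallback: move the stereocontrol from the catalyst to a stoichiometric chiral auxiliary on boron. Starting from farnesol 1, borylation with B2(OH)4 and [Pd(MeCN)4](BF4)2 in DMSO/MeOH would give [(2E,6E)-3,7,11-trimethyldodeca-2,6,10-trien-1-yl]boronic acid F1. Esterification with diisopropyl (R,R)-tartrate over MgSO4 would give the tartrate farnesylboronate F2. This more electrophilic boronate should add to glyoxal 4 in toluene over 4 Å molecular sieves at −78 °C through the same chair, with the aldehyde face set by the tartrate (the (R,R)-ester is the one expected to deliver to the Si face). Hydrolytic work-up returns the route at ketol 6.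

**Step 2.**
- What may go wrong: oxidative degradation of the free, electron-rich phenol ring, or further oxidation of the ring-closed lactol form of the product by the selenium reagent at high temperature.
- Fallback: replace the direct oxidation by halogenation followed by Kornblum oxidation. Starting from ketone 3, CuBr2 in refluxing EtOAc/CHCl3 should brominate the acetyl methyl selectively to give 2-bromo-1-(2-hydroxy-6-methylphenyl)ethan-1-one F3. Stirring F3 in DMSO at rt without base (base would close the benzofuranone ring) should oxidise the C–Br carbon and return the route at glyoxal 4.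

**Step 5.**
- What may go wrong: transfer of the acetyl group from the neighbouring aryl ester to C2 of the samarium enolate (a Baker–Venkataraman-type O→C acyl shift) before the enolate is protonated.
- Fallback: leave out the ester activation altogether. Starting from ketol 6 (that is, also omitting step 4), reduction with SmI2 and HMPA in THF/MeOH from −78 °C to 0 °C should expel hydroxide from the ketyl. This is slower than acetate loss but is a known reaction of α-hydroxy ketones; no ester is present to migrate and the phenol needs no protection. The route is rejoined at target 9. No compound outside the route is made (entry F0).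

## Further compounds

F1 | step 3 | [(2E,6E)-3,7,11-trimethyldodeca-2,6,10-trien-1-yl]boronic acid | OB(O)C/C=C(\C)CC/C=C(\C)CCC=C(C)C
F2 | step 3 | diisopropyl (4R,5R)-2-[(2E,6E)-3,7,11-trimethyldodeca-2,6,10-trien-1-yl]-1,3,2-dioxaborolane-4,5-dicarboxylate | CC(C)OC(=O)[C@@H]1OB(C/C=C(\C)CC/C=C(\C)CCC=C(C)C)O[C@H]1C(=O)OC(C)C
F3 | step 2 | 2-bromo-1-(2-hydroxy-6-methylphenyl)ethan-1-one | Cc1cccc(O)c1C(=O)CBr
F0 | step 5 | none | none
A1 | alternative 1 | diethyl (2E,6E)-3,7,11-trimethyldodeca-2,6,10-trien-1-yl phosphate | CCOP(=O)(OCC)OC/C=C(\C)CC/C=C(\C)CCC=C(C)C
A2 | alternative 1 | 2-ethynyl-1-methoxy-3-methylbenzene | C#Cc1c(C)cccc1OC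
A3 | alternative 1 | 2-[(3S,6E)-3-ethenyl-3,7,11-trimethyldodeca-6,10-dien-1-yn-1-yl]-1-methoxy-3-methylbenzene | C=C[C@](C)(CC/C=C(\C)CCC=C(C)C)C#Cc1c(C)cccc1OC
A4 | alternative 2 | (2E,6E)-1-(2-methoxy-6-methylphenyl)-3,7,11-trimethyldodeca-2,6,10-trien-1-one | COc1cccc(C)c1C(=O)/C=C(\C)CC/C=C(\C)CCC=C(C)C
A5 | alternative 3 | 4-hydroxy-5-methyl-2H-chromen-2-one | Cc1cccc2OC(=O)C=C(O)c12
A6 | alternative 3 | 5-methyl-4-{[(2E,6E)-3,7,11-trimethyldodeca-2,6,10-trien-1-yl]oxy}-2H-chromen-2-one | Cc1cccc2OC(=O)C=C(OC/C=C(\C)CC/C=C(\C)CCC=C(C)C)c12
A7 | alternative 3 | 4-hydroxy-5-methyl-3-[(3S,6E)-3,7,11-trimethyldodeca-1,6,10-trien-3-yl]-2H-chromen-2-one | C=C[C@](C)(CC/C=C(\C)CCC=C(C)C)C1=C(O)c2c(C)cccc2OC1=O
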